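J, the substrate, leaves in two directions at once, and I set out to reckon what share Q holds among Q, E and L in each vessel.

| flask | J | Z | time | remark |
|---|---|---|---|---|
| eta | 0.010 M | 55 µM | 80 s | everything together in a closed stirred flask, run for 80 s |
| epsilon | 0.010 M | 55 µM |  | one stirred flow tank at steady state, fed with the mixture as stated, mean residence time 80 s |
| zeta | 0.010 M | 55 µM |  | one stirred flow tank at steady state, fed with the mixture as stated, mean residence time 400 s |
| gamma | 0.010 M | 55 µM | 80 s | a tube with plug flow, the mixed feed as stated, residence time 80 s |

* the set-up with the highest share of Q in all that became Q or E or L, at the outlet or at the end ("none" if the first two lie within 2 percentage points) (eta / epsilon / zeta / gamma / none)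
* share of Q in all that became Q or E or L, at the outlet or at the end, eta
* share of Q in all that became Q or E or L, at the outlet or at the end, epsilon
* share of Q in all that became Q or E or L, at the outlet or at the end, zeta
* share of Q in all that became Q or E or L, at the outlet or at the end, gamma

    J ⇌ Q (K1 = 2.3, k1 = 0.00608 s⁻¹)
    Q + G ⇌ E + G, rate k2*[G]*[Q] forward; the back reaction follows from the equilibrium constant (K2 = 0.52, k2 = 5.84 M⁻¹ s⁻¹)
    Z → G (k3 = 0.00439 s⁻¹)
    L ⇌ J (k4 = 0.0118 s⁻¹)
    E + G ⇌ L + G, rate k5*[G]*[E] forward; the back reaction follows from the equilibrium constant (K5 = 0.459, k5 = 14.2 M⁻¹ s⁻¹)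

- My bench rule was the branching ratio. J goes to Q with f = 0.00608 s⁻¹ and to L, by step four run backwards, with b = 0.00648 s⁻¹, so Q starts with 48.4% of the products.
- The rule needs products that have not yet gone back. L returns to J with d = 0.0118 s⁻¹, and d times the 80 s run is 0.944, which is not small, so in eta the rule had stopped working.
- I took products in eta as half the run old on average. Q returns with r = 0.002643 s⁻¹, slower than L does, so Q/L grew to 1.35. That gave a share of 57.5% in eta, and the same in the tube gamma, whose parcels keep the same clock.
- Next I asked whether E counted. Z becomes G with g = 0.00439 s⁻¹, so integrating G over time t gives Z(t − (1 − exp(−gt))/g). The fastest catalysed step is L to E, with c = 30.9 M⁻¹ s⁻¹, and G makes it pseudo-first-order in L.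
- My carried quantity was X = 0.0213 for eta, the catalyst exposure, c times the integral of G over a parcel's time. It was far smaller than dt, so I dropped E in eta and gamma.
- In a tank of residence time τ, G stands at Zgτ/(1 + gτ), and I took E as X times L. Epsilon gave X = 0.0354 and Q/L = 1.51, so 59.3%. Zeta gave X = 0.434 and Q/L = 2.61, so 64.5%, and I named zeta best.
- The forecast gave 57.5% for eta, 59.4% for epsilon, 64.5% for zeta and 57.5% for gamma, and named zeta. Its grounds included this: “E stays minor at short times because the catalyst is still forming”.
- The simulation gave 57.5% for eta, 59.4% for epsilon, 64.5% for zeta and 57.5% for gamma, with zeta best.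
- In eta, X was 0.0213 against dt of 0.944, and moving each setting singly by one factor shifted the share as follows, strongest first: time (2.4 points), then Z (0.076 points), then J (under 0.05 points). In zeta, X of 0.434 times the L reading of 15.4% of the J charged came to 6.68%, and E stood at 7.40% of the J charged.

The numbers of this flask were set for the occasion, and the outcome is calculated.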